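Gamma was the run I leaned on, because it climbed furthest of the earlier runs.

all flasks: starting material 0.15 M
- delta: reagent 1.5 equiv; free catalyst 0.035 mol%; run made earlier
- gamma: reagent 1.5 equiv; free catalyst 0.054 mol%; run made earlier
- zeta: reagent 0.76 equiv; free catalyst 0.05 mol%; run made earlier
- Thursday's: reagent 1.50 equiv; free catalyst 0.05 mol%; time 2.0 min
- Tuesday's: reagent 0.380 equiv; free catalyst 0.05 mol%; time 2.0 min
- Friday's: reagent 1.50 equiv; free catalyst 0.08 mol%; time 2.0 min
- Wednesday's: reagent 0.380 equiv; free catalyst 0.08 mol%; time 2.0 min

| run | time / s | target / % |
|---|---|---|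
| delta | 10.0 | 7 |
| delta | 30.0 | 22 |
| delta | 60.0 | 37 |
| delta | 80.0 | 50 |
| delta | 120 | 71 |
| gamma | 25.0 | 24 |
| gamma | 50.0 | 49 |
| gamma | 80.0 | 72 |
| gamma | 90.0 | 77 |
| gamma | 120 | 94 |
| zeta | 25.0 | 17 |
| zeta | 50.0 | 27 |
| zeta | 80.0 | 40 |
| zeta | 90.0 | 43 |
| zeta | 120 | 54 |

(each reading ± 1.5 percentage points)



1. ranking by amount of target, in percent of the starting material charged, from high to low, at 2.0 min (Thursday's / Tuesday's / Friday's / Wednesday's)
2. the same order at 25 s (Thursday's / Tuesday's / Friday's / Wednesday's)
3. the amount of target, in percent of the starting material charged of the flask you put first, at 2.0 min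
4. the amount of target, in percent of the starting material charged of the flask you put last, at 2.0 min

Delta and gamma, with the same reagent, reached about the same height at different times: 71% at 120 s and 72% at 80.0 s. Dividing the two times, and so the two rates, gave 1.50, and gamma's loading of free catalyst over delta's gave 1.54. So I carried one number with no time left in it, the speed ratio, Thursday's loading of free catalyst over gamma's at the same reagent, 0.926.

Multiplied by the ratio, Thursday's 2.0 min stood at 111 s on gamma's clock. That lay between gamma's 77% at 90.0 s and 94% at 120 s, and a straight line between them gave 89.0%. Friday's ratio was 1.48, which put it at 178 s, past every gamma reading, and this was the weak link. Extending gamma's last stretch to full conversion ended at 131 s on the clock. On that line my estimate put Friday's at full conversion after about 88.5 s, and its last 31.5 s lay past gamma's last reading on that clock. I committed to 89.0% for Thursday's and left Friday's open. The flasks with 0.380 equiv of reagent had less than any earlier run, so I gave the ratio no say there.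

The forecast gave Friday's > Thursday's > Wednesday's > Tuesday's at 2.0 min and Friday's > Thursday's > Wednesday's > Tuesday's at 25 s, with 99% first and 32% last, holding that “the rate is first order in catalyst”.

The simulation gave Thursday's > Friday's > Wednesday's > Tuesday's at 2.0 min and Friday's > Thursday's > Wednesday's > Tuesday's at 25 s, with 90.1% first and 27.7% last.

    reagent + free catalyst + target → free catalyst + over-reaction product (k = 4100 L² mol⁻² s⁻¹)
    starting material + free catalyst → catalyst intermediate A (k = 32100 L mol⁻¹ s⁻¹)
    catalyst intermediate C → free catalyst + target (k = 73.4 s⁻¹)
    reagent + catalyst intermediate B ⇌ catalyst intermediate C (K = 2.31 L mol⁻¹, k = 3540 L mol⁻¹ s⁻¹)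
    catalyst intermediate A → catalyst intermediate B (k = 133 s⁻¹)

Thursday's, at 111 s on gamma's clock, held 90.1% of target against my 89.0%. Friday's held 57.6%, less than Thursday's, with 0% starting material left and 42.4% as over-reaction product. Thursday's flask read at 80 s keeps the ratio 0.926, which puts it at 74.1 s on the clock, between gamma's 49% at 50.0 s and 72% at 80.0 s. The straight line there gave 67.5%, and that flask held 67.7% of target.

The numbers in the tables were generated by integration with constants of no real substance; scatter was added.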